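Assumption: the biaryl axis between the two flavan units carries only two ortho substituents (the C7 oxygen of one ring, C4a of the other) and is treated as freely rotating, so the four sp3 centres are the only stereochemical elements to be controlled.

Convention: unit 1 is the flavan joined through its C6, unit 2 the flavan joined through its C5; ring A is the benzo ring of a chroman, ring B the 2-aryl group.

## The problem

The target is a dimer of 7,8,3',4'-tetrahydroxyflavan-3-ol in which C6 of unit 1 is bonded to C5 of unit 2. The two halves are therefore constitutionally different, although each has the same (2R,3S) 2,3-trans configuration. In unit 2 the biaryl bond sits next to C4a, peri to C4, a position that electrophilic substitution of a 7,8-dioxygenated ring A does not reach; this decides how the carbon skeleton must be assembled. The four stereocentres form two pairs on either side of the biaryl bond. Within a pair C2 can direct C3 (trans), but one pair cannot direct the other, so the absolute configuration at both C2 atoms has to come from a reagent or catalyst. Eight phenols, arranged as two catechol rings B and two 7,8-dihydroxy rings A, oxidise readily in air or base and must stay masked to the last step by groups that leave under neutral conditions. Each C2–O1 bond is a benzylic ether activated by the para oxygen of ring B; strong Lewis acids open it, and at the flavanone oxidation level a retro-oxa-Michael reaction would erase C2. The feature that opens the problem is that each C2 is an sp3 carbon bearing ring B and O1. With C4 as a ketone and C2=C3 as an alkene, C2 becomes the β-carbon of a 7,8-dioxygenated chromone, which can accept the ring B aryl group by 1,4-addition.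

## Retrosynthesis

**Target 19 to octabenzyl ether 18.** The eight O–benzyl bonds are cut first. Benzyl is the only common phenol protection that leaves by neutral hydrogenolysis; methyl ethers would need BBr3 on a finished flavan-3-ol, which the C2–O1 bonds would not survive. The consequence is that every phenol must be a benzyl ether before the saturated pyran rings exist.

**18 to tetraol 17 to bis(dihydroflavonol) 16.** The two C4 methylene groups are traced back to C4 carbinols and then C4 ketones. This reintroduces the carbonyl that activates both C3 (through its enol) and C2 (through the enone). The forward steps are a hydride reduction and an ionic hydrogenation. The latter is favoured because the C4 cation is stabilised by O1 (ortho) and the C7 ether (para), while the C3 alcohol cannot ionise.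

**16 to bis(flavanone) 13.** The two C3–O bonds are cut. Carrying the C3 oxygen through the arylation instead would require a 3-oxygenated chromone, a much poorer acceptor whose C3 would then be set by an uncontrolled protonation. Installing oxygen afterwards lets the C2 aryl group direct it: the silyl enol ether 14 is epoxidised anti to the aryl group (15) and opens to the trans α-hydroxy ketone. The forward reaction must enolise without generating a free enolate, which would expel the O1 phenoxide.

**13 to bichromone 11 and two equivalents of boronic acid 12.** Both C2–aryl bonds are cut in the key step. The neighbouring cut, O1–C2 (oxa-Michael closure of a chalcone), is reversible and hard to make enantioselective without an extra activating group. Cutting C2–aryl turns the problem into a catalytic asymmetric conjugate addition of an arylboronic acid to a chromone, a reaction class established for exactly this acceptor. The precursor 11 is flat and achiral; 12 is commercial. The forward reaction must exert catalyst control twice and must not be basic.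

**11 to tetraphenol 10 to tetramethyl ether 9.** This is a protecting-group exchange. It is needed because the only short entry to the unit 2 substitution pattern uses commercial methyl ethers, and the chelation-controlled demethylation further back would strip benzyl ethers unselectively. The exchange is placed at the bichromone, which has no stereocentre, no benzylic ether and no enolisable position.

**9 to bis(2-hydroxyacetophenone) 7 (through bis-enaminone 8), and 7 to biaryl 6.** O1–C2 and C2–C3 of both pyranone rings are cut; the two C2 carbons come from dimethylformamide dimethyl acetal, so both rings close in one operation. 7 arises from 6 by removing the single methyl ether that lies ortho to an acetyl group.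

**6 to bromide 2 and triflate 4 (through boronate 5); 2 from 1; 4 from 3.** The biaryl bond is cut. In unit 1 the carbon is para to the free phenol of commercial 1-(2-hydroxy-3,4-dimethoxyphenyl)ethanone 1 and is brominated directly to 2. In unit 2 the carbon ortho to the acetyl group cannot be halogenated, but in commercial 1-(6-hydroxy-2,3,4-trimethoxyphenyl)ethanone 3 it already carries a phenol. Triflation to 4 turns the one oxygen the target does not need into the leaving group, and the pyranone is later closed onto the other ortho oxygen. The coupling joins two carbons with one ortho substituent each and is sterically undemanding. The benzyl ethers of gallacetophenone cannot be used here because they would not survive the chelation-controlled demethylation.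

## Roads not taken

**Alternative 1:** ring A of unit 2 built by cyclobutenone ring expansion. The cut is the C4a–C8a bond of unit 2 and, with it, the whole of that benzene ring. Heating a cyclobutenone precursor would open the four-membered ring to a dienylketene, whose 6π-electrocyclisation and tautomerisation would give the biaryl phenol A1. In A1 ring A of unit 2 is complete, its C8a hydroxyl is free and C2–C3 of unit 2 are still an acetonide-protected diol on a side chain.
- Merits: the substitution pattern of the awkward ring A is fixed unambiguously by the way the cyclobutenone is assembled, with no cross-coupling at a hindered carbon; the step needs no metal; and the phenol is delivered ready for ring closure. In this respect it is better than the chosen plan, which pays for the same pattern with a triflate detour and a methyl-to-benzyl exchange.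
- Weak points: unit 1 must already be a complete, protected flavan-3-ol and be carried through the organometallic steps that build the cyclobutenone. The four stereocentres come from at least two separate asymmetric operations. After A1 the unit 2 pyran ring still has to be closed at a benzylic carbon that ionises easily, so its configuration is at risk.
- Comparison: the chosen plan is convergent, keeps all material flat and achiral up to the key step, and sets both C2 centres in one catalytic operation.

**Alternative 2:** double intramolecular aryl etherification. Both O1–C8a bonds are cut. Pd(OAc)2 with a bulky di-tert-butyl biaryl phosphine and Cs2CO3 would couple each C2 hydroxyl with the aryl chloride at C8a and give the fully protected target A2 (six benzyl ethers, two diphenylmethylene ketals).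
- Merits: the C2–O bonds are never broken, so all four stereocentres are in place beforehand and are retained. They could come from a natural flavan-3-ol after removal of its ring A. A2 is only one deprotection from the target and no redox adjustment at C3 or C4 is needed. On stereochemical security and end-game length this road is better than the chosen one.
- Weak points: the alkoxide bound to divalent palladium is secondary and benzylic with a β-hydrogen, so β-hydride elimination to the ketone competes. Each aryl chloride is electron-rich and flanked by two ortho substituents, which slows oxidative addition to zerovalent palladium, and this must succeed twice in one molecule. Clean excision of ring A from a flavan-3-ol has no dependable precedent, and a hexasubstituted biaryl bis-chloride must then be attached to two C4 carbons, which makes the precursor long.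
- Comparison: the chosen plan offers a key step with direct precedent on its acceptor class and a precursor available in seven steps from commercial ketones.

**Alternative 3:** double ortho-quinone methide cycloaddition. O1–C2 and C3–C4 are cut in both units. A chiral BINOL-derived phosphoric acid would dehydrate the bis(ortho-hydroxybenzyl alcohol) A4 to two ortho-quinone methides, and each would add the (E)-enol acetate A5 in a [4+2] cycloaddition to give the octa-O-benzyl target 3,3'-diacetate A3.
- Merits: this is the most convergent plan. Both pyran rings and all four stereocentres arise in one step at the correct oxidation level (the E geometry translates into 2,3-trans), and A3 needs only acetate removal and hydrogenolysis. If it worked it would be about three steps shorter than the chosen route.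
- Weak points: the quinone methides are unsubstituted at the methide carbon, which makes them slow to form from primary alcohols, prone to dimerise, and poorly organised by the chiral phosphate. The regiochemistry requires the styrene-type polarisation of A5 by ring B to override its enol ester polarisation, and a stepwise pathway would scramble the 2,3 relationship. A4 carries the same difficult substitution at unit 2 and is no easier to make than biaryl 6.
- Comparison: the chosen plan relies on a stereodetermining step whose sense and level of induction are established for chromones, at the price of three extra redox steps after it.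

Key step: step 8

## Route

Step 1
Reactants: 1 1-(2-hydroxy-3,4-dimethoxyphenyl)ethanone
Product: 2 1-(5-bromo-2-hydroxy-3,4-dimethoxyphenyl)ethanone
Conditions: NBS, MeCN, 0 °C to rt
Reagents that add atoms: N-bromosuccinimide, O=C1CCC(=O)N1Br
Why: Electrophilic aromatic bromination; C5 is para to the free phenol and ortho to the C4 methoxy group, whereas the only other open position, C6, is ortho to the deactivating acetyl group, so one regioisomer is expected.

Step 2
Reactants: 3 1-(6-hydroxy-2,3,4-trimethoxyphenyl)ethanone
Product: 4 2-acetyl-3,4,5-trimethoxyphenyl trifluoromethanesulfonate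
Conditions: Tf2O, pyridine, CH2Cl2, 0 °C
Reagents that add atoms: trifluoromethanesulfonic anhydride, O=S(=O)(OS(=O)(=O)C(F)(F)F)C(F)(F)F
Why: O-Sulfonylation of a phenol; it converts the oxygen ortho to the acetyl group, which the target does not contain, into a leaving group at the carbon that becomes C5 of unit 2.

Step 3
Reactants: 2 1-(5-bromo-2-hydroxy-3,4-dimethoxyphenyl)ethanone; 4 2-acetyl-3,4,5-trimethoxyphenyl trifluoromethanesulfonate
Product: 6 1-[5-(2-acetyl-3,4,5-trimethoxyphenyl)-2-hydroxy-3,4-dimethoxyphenyl]ethanone, via pinacol boronate 5 (not isolated)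
Conditions: 2, B2pin2, KOAc, PdCl2(dppf), 1,4-dioxane, 90 °C; then 4, aq K3PO4, 90 °C
Reagents that add atoms: none
Why: Miyaura borylation of the aryl bromide followed in the same flask by Suzuki–Miyaura coupling; the triflate is activated by its ortho acetyl group and the new biaryl bond has only one ortho substituent on each side, so the coupling is not sterically demanding.

Step 4
Reactants: 6 1-[5-(2-acetyl-3,4,5-trimethoxyphenyl)-2-hydroxy-3,4-dimethoxyphenyl]ethanone
Product: 7 1-[5-(2-acetyl-3-hydroxy-4,5-dimethoxyphenyl)-2-hydroxy-3,4-dimethoxyphenyl]ethanone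
Conditions: BCl3, CH2Cl2, −78 to 0 °C; aq work-up
Reagents that add atoms: none
Why: Chelation-controlled ether cleavage; BCl3 bound to the acetyl oxygen removes only the methyl ether ortho to that carbonyl, since the other four methoxy groups cannot form the six-membered chelate, and any over-cleavage is tolerable because all methyl ethers fall in step 6.

Step 5
Reactants: 7 1-[5-(2-acetyl-3-hydroxy-4,5-dimethoxyphenyl)-2-hydroxy-3,4-dimethoxyphenyl]ethanone
Product: 9 7,7',8,8'-tetramethoxy-4H,4'H-[5,6'-bichromene]-4,4'-dione, via bis-enaminone 8 (not isolated)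
Conditions: Me2NCH(OMe)2, toluene, 100 °C; then conc. HCl, CH2Cl2, rt
Reagents that add atoms: N,N-dimethylformamide dimethyl acetal, COC(OC)N(C)C
Why: Enaminone route to chromones; both acetyl groups condense with the formamide acetal and acid then drives conjugate addition of each ortho phenol with loss of dimethylamine, closing both pyranone rings with the acetal carbon as C2.

Step 6
Reactants: 9 7,7',8,8'-tetramethoxy-4H,4'H-[5,6'-bichromene]-4,4'-dione
Product: 10 7,7',8,8'-tetrahydroxy-4H,4'H-[5,6'-bichromene]-4,4'-dione
Conditions: BBr3, CH2Cl2, −78 °C to rt; MeOH quench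
Reagents that add atoms: none
Why: Lewis-acid cleavage of aryl methyl ethers; the fully aromatic bichromone has no stereocentre and no acid-labile bond, which is why the protecting-group exchange is placed here.

Step 7
Reactants: 10 7,7',8,8'-tetrahydroxy-4H,4'H-[5,6'-bichromene]-4,4'-dione
Product: 11 7,7',8,8'-tetrakis(benzyloxy)-4H,4'H-[5,6'-bichromene]-4,4'-dione
Conditions: BnBr, K2CO3, DMF, 50 °C, under N2
Reagents that add atoms: benzyl bromide, BrCc1ccccc1
Why: Williamson ether synthesis on all four phenols; benzyl ethers survive the later Lewis-acidic, oxidative, hydride and protic steps and leave by neutral hydrogenolysis.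

Step 8
Reactants: 11 7,7',8,8'-tetrakis(benzyloxy)-4H,4'H-[5,6'-bichromene]-4,4'-dione; 12 3,4-bis(benzyloxy)phenylboronic acid
Product: 13 (2S,2'S)-7,7',8,8'-tetrakis(benzyloxy)-2,2'-bis[3,4-bis(benzyloxy)phenyl]-2,2',3,3'-tetrahydro-4H,4'H-[5,6'-bichromene]-4,4'-dione
Conditions: 12 (5 equiv), Pd(OCOCF3)2 (15 mol %), (R)-t-BuPyOx (18 mol %), NH4PF6, H2O, ClCH2CH2Cl, 60 °C
Reagents that add atoms: none
Why: The boronic acid transmetallates to a cationic divalent palladium centre held by the pyridine-oxazoline ligand, the aryl–palladium species inserts the C2=C3 bond of a chromone with the aryl group going to C2, and water protonates the palladium enolate, releasing the flavanone without any change of oxidation state at the metal. The closest known reaction is the asymmetric conjugate addition of arylboronic acids to chromones under Pd(OCOCF3)2 and the same ligand class, which gives flavanones; here it is applied twice in one molecule. No ring is closed. Each new C2 stereocentre is set by the ligand, whose tert-butyl group differentiates the two faces of the bound chromone in the insertion step; the (R)-ligand is chosen because the (S)-ligand is known to deliver the aryl group to the opposite face, and the sense would be confirmed by circular dichroism of 13. The two chromones are remote from each other and react independently, so facial errors end up mainly in the heterochiral diastereomer, which can be separated, and the (2S,2'S) product is enriched in enantiopurity. The step needs 1,4- over 1,2-addition, which the soft aryl–palladium nucleophile and the vinylogous ester character of the chromone secure, and regioselectivity for C2, the only β-carbon. It also needs freedom from base, and the neutral aqueous conditions prevent retro-oxa-Michael opening of the flavanones. Excess boronic acid compensates for protodeboronation of the electron-rich aryl group.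

Step 9
Reactants: 13 (2S,2'S)-7,7',8,8'-tetrakis(benzyloxy)-2,2'-bis[3,4-bis(benzyloxy)phenyl]-2,2',3,3'-tetrahydro-4H,4'H-[5,6'-bichromene]-4,4'-dione
Product: 16 (2R,2'R,3R,3'R)-7,7',8,8'-tetrakis(benzyloxy)-2,2'-bis[3,4-bis(benzyloxy)phenyl]-3,3'-dihydroxy-2,2',3,3'-tetrahydro-4H,4'H-[5,6'-bichromene]-4,4'-dione, via bis(silyl enol ether) 14 (not isolated), via bis(silyloxy epoxide) 15 (not isolated)
Conditions: TMSOTf, Et3N, CH2Cl2, 0 °C; then dimethyldioxirane, acetone/CH2Cl2, −40 to 0 °C; then citric acid, MeOH/THF, 0 °C
Reagents that add atoms: dimethyldioxirane, CC1(C)OO1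
Why: Rubottom oxidation; soft enolisation with silyl triflate and amine avoids a free enolate and hence β-elimination of the O1 phenoxide, dimethyldioxirane epoxidises each C3=C4 bond on the face anti to the C2 aryl group, and mild acid opens the silyloxy epoxides to the α-hydroxy ketones, so each C3 is set trans to C2 by substrate control (also the diequatorial, thermodynamically preferred arrangement).

Step 10
Reactants: 16 (2R,2'R,3R,3'R)-7,7',8,8'-tetrakis(benzyloxy)-2,2'-bis[3,4-bis(benzyloxy)phenyl]-3,3'-dihydroxy-2,2',3,3'-tetrahydro-4H,4'H-[5,6'-bichromene]-4,4'-dione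
Product: 17 (2R,2'R,3S,3'S,4R,4'R)-7,7',8,8'-tetrakis(benzyloxy)-2,2'-bis[3,4-bis(benzyloxy)phenyl]-[5,6'-bichromane]-3,3',4,4'-tetrol
Conditions: NaBH4, THF/MeOH, 0 °C
Reagents that add atoms: none
Why: Hydride reduction of the two aryl ketones to benzylic alcohols; the C4 configuration (expected mainly 3,4-trans) is of no consequence because C4 becomes a methylene group in step 11.

Step 11
Reactants: 17 (2R,2'R,3S,3'S,4R,4'R)-7,7',8,8'-tetrakis(benzyloxy)-2,2'-bis[3,4-bis(benzyloxy)phenyl]-[5,6'-bichromane]-3,3',4,4'-tetrol
Product: 18 (2R,2'R,3S,3'S)-7,7',8,8'-tetrakis(benzyloxy)-2,2'-bis[3,4-bis(benzyloxy)phenyl]-[5,6'-bichromane]-3,3'-diol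
Conditions: Et3SiH, CF3CO2H, CH2Cl2, −20 to 0 °C; aq NaHCO3
Reagents that add atoms: none
Why: Ionic hydrogenation; acid ionises each C4 alcohol to a benzylic cation stabilised by O1 (ortho) and the C7 benzyloxy group (para) and triethylsilane delivers hydride, while the secondary C3 alcohols cannot ionise and C2 and C3 are untouched.

Step 12
Reactants: 18 (2R,2'R,3S,3'S)-7,7',8,8'-tetrakis(benzyloxy)-2,2'-bis[3,4-bis(benzyloxy)phenyl]-[5,6'-bichromane]-3,3'-diol
Product: 19 (2R,2'R,3S,3'S)-2,2'-bis(3,4-dihydroxyphenyl)-[5,6'-bichromane]-3,3',7,7',8,8'-hexol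
Conditions: H2 (1 atm), Pd(OH)2/C, THF/MeOH, rt; filtration under argon
Reagents that add atoms: none
Why: Hydrogenolysis of the eight benzyl ethers under neutral conditions; no base or oxidant meets the freed catechol and 7,8-dihydroxy rings and the four stereocentres are not involved.

## Compound list

1 | 1-(2-hydroxy-3,4-dimethoxyphenyl)ethanone | CC(=O)c1ccc(OC)c(OC)c1O | starting material
2 | 1-(5-bromo-2-hydroxy-3,4-dimethoxyphenyl)ethanone | CC(=O)c1cc(Br)c(OC)c(OC)c1O | intermediate
3 | 1-(6-hydroxy-2,3,4-trimethoxyphenyl)ethanone | CC(=O)c1c(O)cc(OC)c(OC)c1OC | starting material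
4 | 2-acetyl-3,4,5-trimethoxyphenyl trifluoromethanesulfonate | CC(=O)c1c(OS(=O)(=O)C(F)(F)F)cc(OC)c(OC)c1OC | intermediate
5 | 1-[2-hydroxy-3,4-dimethoxy-5-(4,4,5,5-tetramethyl-1,3,2-dioxaborolan-2-yl)phenyl]ethanone (formed in the flask in step 3) | CC(=O)c1cc(B2OC(C)(C)C(C)(C)O2)c(OC)c(OC)c1O | intermediate
6 | 1-[5-(2-acetyl-3,4,5-trimethoxyphenyl)-2-hydroxy-3,4-dimethoxyphenyl]ethanone | CC(=O)c1cc(-c2cc(OC)c(OC)c(OC)c2C(C)=O)c(OC)c(OC)c1O | intermediate
7 | 1-[5-(2-acetyl-3-hydroxy-4,5-dimethoxyphenyl)-2-hydroxy-3,4-dimethoxyphenyl]ethanone | CC(=O)c1cc(-c2cc(OC)c(OC)c(O)c2C(C)=O)c(OC)c(OC)c1O | intermediate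
8 | (E)-3-(dimethylamino)-1-[5-[2-[(E)-3-(dimethylamino)prop-2-enoyl]-3-hydroxy-4,5-dimethoxyphenyl]-2-hydroxy-3,4-dimethoxyphenyl]prop-2-en-1-one (formed in the flask in step 5) | CN(C)/C=C/C(=O)c1cc(-c2cc(OC)c(OC)c(O)c2C(=O)/C=C/N(C)C)c(OC)c(OC)c1O | intermediate
9 | 7,7',8,8'-tetramethoxy-4H,4'H-[5,6'-bichromene]-4,4'-dione | O=c1ccoc2c(OC)c(OC)c(-c3cc(OC)c(OC)c4occc(=O)c34)cc12 | intermediate
10 | 7,7',8,8'-tetrahydroxy-4H,4'H-[5,6'-bichromene]-4,4'-dione | O=c1ccoc2c(O)c(O)c(-c3cc(O)c(O)c4occc(=O)c34)cc12 | intermediate
11 | 7,7',8,8'-tetrakis(benzyloxy)-4H,4'H-[5,6'-bichromene]-4,4'-dione | O=c1ccoc2c(OCc6ccccc6)c(OCc6ccccc6)c(-c3cc(OCc6ccccc6)c(OCc6ccccc6)c4occc(=O)c34)cc12 | intermediate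
12 | 3,4-bis(benzyloxy)phenylboronic acid | OB(O)c1ccc(OCc2ccccc2)c(OCc2ccccc2)c1 | starting material
13 | (2S,2'S)-7,7',8,8'-tetrakis(benzyloxy)-2,2'-bis[3,4-bis(benzyloxy)phenyl]-2,2',3,3'-tetrahydro-4H,4'H-[5,6'-bichromene]-4,4'-dione | c6ccccc6COc1ccc([C@H]2Oc3c(cc(-c4cc(OCc6ccccc6)c(OCc6ccccc6)c5c4C(=O)C[C@@H](c4ccc(OCc6ccccc6)c(OCc6ccccc6)c4)O5)c(OCc6ccccc6)c3OCc6ccccc6)C(=O)C2)cc1OCc6ccccc6 | intermediate
14 | (2S,2'S)-7,7',8,8'-tetrakis(benzyloxy)-2,2'-bis[3,4-bis(benzyloxy)phenyl]-4,4'-bis(trimethylsilyloxy)-2H,2'H-5,6'-bichromene (formed in the flask in step 9) | c6ccccc6COc1ccc([C@H]2Oc3c(cc(-c4cc(OCc6ccccc6)c(OCc6ccccc6)c5c4C(O[Si](C)(C)C)=C[C@@H](c4ccc(OCc6ccccc6)c(OCc6ccccc6)c4)O5)c(OCc6ccccc6)c3OCc6ccccc6)C(O[Si](C)(C)C)=C2)cc1OCc6ccccc6 | intermediate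
15 | bis(3,4-epoxide) of 14, each epoxide oxygen on the face opposite the C2 aryl group and each C4 carrying the trimethylsilyloxy group (formed in the flask in step 9) | c6ccccc6COc1ccc([C@H]2Oc3c(cc(-c4cc(OCc6ccccc6)c(OCc6ccccc6)c5c4[C@]8(O[Si](C)(C)C)O[C@@H]8[C@@H](c4ccc(OCc6ccccc6)c(OCc6ccccc6)c4)O5)c(OCc6ccccc6)c3OCc6ccccc6)[C@]7(O[Si](C)(C)C)O[C@H]27)cc1OCc6ccccc6 | intermediate
16 | (2R,2'R,3R,3'R)-7,7',8,8'-tetrakis(benzyloxy)-2,2'-bis[3,4-bis(benzyloxy)phenyl]-3,3'-dihydroxy-2,2',3,3'-tetrahydro-4H,4'H-[5,6'-bichromene]-4,4'-dione | c6ccccc6COc1ccc([C@H]2Oc3c(cc(-c4cc(OCc6ccccc6)c(OCc6ccccc6)c5c4C(=O)[C@H](O)[C@@H](c4ccc(OCc6ccccc6)c(OCc6ccccc6)c4)O5)c(OCc6ccccc6)c3OCc6ccccc6)C(=O)[C@@H]2O)cc1OCc6ccccc6 | intermediate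
17 | (2R,2'R,3S,3'S,4R,4'R)-7,7',8,8'-tetrakis(benzyloxy)-2,2'-bis[3,4-bis(benzyloxy)phenyl]-[5,6'-bichromane]-3,3',4,4'-tetrol (major C4 epimer drawn) | c6ccccc6COc1ccc([C@H]2Oc3c(cc(-c4cc(OCc6ccccc6)c(OCc6ccccc6)c5c4[C@@H](O)[C@H](O)[C@@H](c4ccc(OCc6ccccc6)c(OCc6ccccc6)c4)O5)c(OCc6ccccc6)c3OCc6ccccc6)[C@@H](O)[C@@H]2O)cc1OCc6ccccc6 | intermediate
18 | (2R,2'R,3S,3'S)-7,7',8,8'-tetrakis(benzyloxy)-2,2'-bis[3,4-bis(benzyloxy)phenyl]-[5,6'-bichromane]-3,3'-diol | c6ccccc6COc1ccc([C@H]2Oc3c(cc(-c4cc(OCc6ccccc6)c(OCc6ccccc6)c5c4C[C@H](O)[C@@H](c4ccc(OCc6ccccc6)c(OCc6ccccc6)c4)O5)c(OCc6ccccc6)c3OCc6ccccc6)C[C@@H]2O)cc1OCc6ccccc6 | intermediate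
19 | (2R,2'R,3S,3'S)-2,2'-bis(3,4-dihydroxyphenyl)-[5,6'-bichromane]-3,3',7,7',8,8'-hexol (CNP0319747.1) | Oc1ccc([C@H]2Oc3c(cc(-c4cc(O)c(O)c5c4C[C@H](O)[C@@H](c4ccc(O)c(O)c4)O5)c(O)c3O)C[C@@H]2O)cc1O | target

## Step count and risk

Total step count: 12. Longest linear sequence: 11 steps (step 1 or step 2, then steps 3 to 12).

**Step 8 (key step).**
- What may go wrong: the second addition may stall. The 7,8-dialkoxy chromones are electron-rich acceptors and the unit 2 carbonyl is twisted by its peri aryl group, while protodeboronation and homocoupling of the electron-rich boronic acid deplete the nucleophile and reduce the catalyst to metal. Facial selectivity may also erode at the more hindered unit 2.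
- Fallback: form O1–C2 instead of C2–aryl. Setting out from 11, aqueous KOH in ethanol would open both pyranones with loss of formate to give 1-[5-(2-acetyl-4,5-bis(benzyloxy)-3-hydroxyphenyl)-3,4-bis(benzyloxy)-2-hydroxyphenyl]ethanone F1. Claisen–Schmidt condensation with 3,4-bis(benzyloxy)benzaldehyde would give the bis(2'-hydroxychalcone) F2. An intramolecular oxa-Michael addition under a quinidine- or quinine-derived thiourea catalyst (pseudoenantiomer chosen for the (2S,2'S) product) would then close both rings and return to 13. That closure is expected to be less selective than the key step, so the homochiral diastereomer would have to be enriched by chromatography and crystallisation.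

**Step 9.**
- What may go wrong: opening of the pyranone by retro-oxa-Michael reaction or epimerisation at C2 during enolisation; incomplete hydroxylation of one of the two units; competing oxidation of the electron-rich benzyloxyarenes.
- Fallback: avoid enolisation altogether. From 13, NaBH4 would give the bis(2,4-cis-flavan-4-ol) F3. Acid-catalysed dehydration (pyridinium p-toluenesulfonate, toluene, heat) would give the bis(flav-3-ene) F4. Hydroboration–oxidation (BH3·THF, then NaOH/H2O2) would place each hydroxyl at C3 anti to the C2 aryl group and rejoin the route at 18, bypassing 16 and 17.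

**Step 11.**
- What may go wrong: diversion of the C4 cation by a 1,2-hydride shift from C3 to give the 3-ketone, capture of the cation by an electron-rich ring of a second molecule (oligomerisation), and partial loss of benzyl ethers in acid.
- Fallback: omit the step and hydrogenolyse 17 directly (H2, Pd(OH)2/C, trace acid). This would remove the benzylic C4 hydroxyls together with the benzyl ethers and arrive at 19. It makes no new compound (F0).

**Step 3.**
- What may go wrong: slow oxidative addition and protodebromination of the electron-rich bromophenol during borylation, protodeboronation of 5, and hydrolysis of the triflate under aqueous base.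
- Fallback: reverse the polarity of the coupling. Triflate 4 would be borylated (B2pin2, PdCl2(dppf), KOAc) to 1-[2,3,4-trimethoxy-6-(4,4,5,5-tetramethyl-1,3,2-dioxaborolan-2-yl)phenyl]ethanone F5. F5 would be coupled with bromide 2 using Pd(OAc)2 and 2-dicyclohexylphosphino-2',6'-dimethoxybiphenyl, returning to 6.

## Further compounds

F1 | step 8 | 1-[5-(2-acetyl-4,5-bis(benzyloxy)-3-hydroxyphenyl)-3,4-bis(benzyloxy)-2-hydroxyphenyl]ethanone | CC(=O)c1cc(-c2cc(OCc6ccccc6)c(OCc6ccccc6)c(O)c2C(C)=O)c(OCc6ccccc6)c(OCc6ccccc6)c1O
F2 | step 8 | bis(2'-hydroxychalcone): (E)-1-[3,4-bis(benzyloxy)-5-[4,5-bis(benzyloxy)-2-[(E)-3-[3,4-bis(benzyloxy)phenyl]prop-2-enoyl]-3-hydroxyphenyl]-2-hydroxyphenyl]-3-[3,4-bis(benzyloxy)phenyl]prop-2-en-1-one | O=C(/C=C/c1ccc(OCc6ccccc6)c(OCc6ccccc6)c1)c1cc(-c2cc(OCc6ccccc6)c(OCc6ccccc6)c(O)c2C(=O)/C=C/c2ccc(OCc6ccccc6)c(OCc6ccccc6)c2)c(OCc6ccccc6)c(OCc6ccccc6)c1O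
F3 | step 9 | (2S,2'S,4S,4'S)-7,7',8,8'-tetrakis(benzyloxy)-2,2'-bis[3,4-bis(benzyloxy)phenyl]-[5,6'-bichromane]-4,4'-diol | c6ccccc6COc1ccc([C@H]2Oc3c(cc(-c4cc(OCc6ccccc6)c(OCc6ccccc6)c5c4[C@@H](O)C[C@@H](c4ccc(OCc6ccccc6)c(OCc6ccccc6)c4)O5)c(OCc6ccccc6)c3OCc6ccccc6)[C@@H](O)C2)cc1OCc6ccccc6
F4 | step 9 | (2S,2'S)-7,7',8,8'-tetrakis(benzyloxy)-2,2'-bis[3,4-bis(benzyloxy)phenyl]-2H,2'H-5,6'-bichromene | c6ccccc6COc1ccc([C@H]2Oc3c(cc(-c4cc(OCc6ccccc6)c(OCc6ccccc6)c5c4C=C[C@@H](c4ccc(OCc6ccccc6)c(OCc6ccccc6)c4)O5)c(OCc6ccccc6)c3OCc6ccccc6)C=C2)cc1OCc6ccccc6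
F0 | step 11 | none | none
F5 | step 3 | 1-[2,3,4-trimethoxy-6-(4,4,5,5-tetramethyl-1,3,2-dioxaborolan-2-yl)phenyl]ethanone | CC(=O)c1c(B2OC(C)(C)C(C)(C)O2)cc(OC)c(OC)c1OC
A1 | alternative 1 | biaryl phenol with ring A of unit 2 complete, free C8a hydroxyl and acetonide-protected side-chain diol | c6ccccc6COc1ccc([C@H]2Oc3c(cc(-c4cc(OCc6ccccc6)c(OCc6ccccc6)c(O)c4C[C@@H]7OC(C)(C)O[C@H]7c8ccc(OCc6ccccc6)c(OCc6ccccc6)c8)c(OCc6ccccc6)c3OCc6ccccc6)C[C@@H]2OCc6ccccc6)cc1OCc6ccccc6
A2 | alternative 2 | fully protected target with six benzyl ethers and two diphenylmethylene ketals | c7ccccc7C1(c7ccccc7)Oc2ccc([C@H]3Oc4c(cc(-c5cc(OCc6ccccc6)c(OCc6ccccc6)c8c5C[C@H](OCc6ccccc6)[C@@H](c5ccc9OC(c7ccccc7)(c7ccccc7)Oc9c5)O8)c(OCc6ccccc6)c4OCc6ccccc6)C[C@@H]3OCc6ccccc6)cc2O1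
A3 | alternative 3 | octa-O-benzyl target 3,3'-diacetate | c6ccccc6COc1ccc([C@H]2Oc3c(cc(-c4cc(OCc6ccccc6)c(OCc6ccccc6)c5c4C[C@H](OC(C)=O)[C@@H](c4ccc(OCc6ccccc6)c(OCc6ccccc6)c4)O5)c(OCc6ccccc6)c3OCc6ccccc6)C[C@@H]2OC(C)=O)cc1OCc6ccccc6
A4 | alternative 3 | 3,4-bis(benzyloxy)-5-[4,5-bis(benzyloxy)-3-hydroxy-2-(hydroxymethyl)phenyl]-2-hydroxybenzyl alcohol | OCc1cc(-c2cc(OCc3ccccc3)c(OCc3ccccc3)c(O)c2CO)c(OCc3ccccc3)c(OCc3ccccc3)c1O
A5 | alternative 3 | (E)-2-[3,4-bis(benzyloxy)phenyl]ethenyl acetate | CC(=O)O/C=C/c1ccc(OCc2ccccc2)c(OCc2ccccc2)c1
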